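| setting | dusk | midnight | summer | flask |
|---|---|---|---|---|
| L | 33 mM | 33 mM | 66 mM | 33 mM |
| Z | 33 mM | 33 mM | 66 mM | 33 mM |
| D | 5.6 equiv | 8.8 equiv | 4 equiv | 4.00 equiv |
| G | 5 mol% | 5 mol% | 5 mol% | 5 mol% |
| X | 5 mol% | 5 mol% | 5 mol% | 5 mol% |
| remark | run made earlier | run made earlier | run made earlier |  |
| time |  |  |  | 10 d |

| run | time / d | L / % | Z / % | Q / % |
|---|---|---|---|---|
| dusk | 0.500 | 16.0 | 40.6 | 26.2 |
| dusk | 0.833 | 6.7 | 35.1 | 31.6 |
| dusk | 1.25 | 3.6 | 28.8 | 35.4 |
| dusk | 2.00 | 1.2 | 23.0 | 36.8 |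
| dusk | 4.00 | 2.3 | 10.5 | 44.4 |
| dusk | 6.00 | 0.1 | 6.3 | 46.7 |
| midnight | 0.500 | 9.4 | 36.6 | 33.1 |
| midnight | 0.833 | 3.0 | 27.7 | 35.7 |
| midnight | 1.25 | 0.7 | 20.0 | 40.6 |
| midnight | 2.00 | 0.6 | 14.5 | 43.9 |
| midnight | 4.00 | 0 | 5.3 | 45.5 |
| midnight | 6.00 | 0 | 3.5 | 49.3 |
| summer | 1.25 | 0.5 | 16.4 | 42.6 |
| summer | 2.50 | 0 | 5.0 | 47.0 |
| summer | 4.00 | 0 | 2.3 | 49.6 |
| summer | 5.00 | 0.9 | 1.8 | 49.3 |
| summer | 6.00 | 0.8 | 0.2 | 50.8 |

(each reading ± 1 percentage point)

- G is single-handed; L and Z are mirror images of each other, charged as a racemate, each of them at the stated concentration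
- an excess is the difference of the two amounts in percent of their sum
- an excess is below zero if the other one leads

- part of the L and Z charged together that has reacted at 10 d
- excess of Q over J in the product at 10 d
- excess of Z over L among what is left of the two at 10 d

If each L and each Z took one D, the flask could not run out of D: together they were 66.0 mM, c_D started at 132 mM, so c_D had a floor of 66.0 mM. That band let me freeze c_D and treat Z as pseudo-first-order.

In the dusk run, which has the flask's c_L and c_G, Z fell from 23.0% at 2.00 d to 6.3% at 6.00 d, a constant of 0.324 d⁻¹. At the middle reading, what had reacted put c_D at 127 mM. Their quotient, 2.54 M⁻¹ d⁻¹, I called b, the first-order loss of Z per unit of c_D at this loading of G.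

L read 1.2% at 2.00 d in the dusk run, so I put c_D in the flask between 99.0 mM, with half the substrate used, and the floor, and froze it at 82.5 mM. Over 10 d that left Z at 6.13% of the total charged, so c stood near 93.9%.

The weak link was b, which rested on a late reading with a scatter of 1 percentage point. I reforged it from the midnight run: Z fell from 36.6% at 0.500 d to 14.5% at 2.00 d, with c_D at 238 mM in the middle, twice the dusk value, and b came to 2.59 M⁻¹ d⁻¹.

The forecast gave c 93% (89% to 96%), eP 2% (−3% to 7%) and eS 100% (98% to 100%), holding that “D is consumed one-to-one”. Its c lay just under mine.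

The flask gave c 94.0%, eP −0.174% and eS 95.3%.

    Q ⇌ J (k = 0.0961 h⁻¹)
    D + G + Z → G + J (k = 54.4 M⁻² h⁻¹)
    L + X ⇌ Z + X, rate k3*[X]*[L] forward; the back reaction follows from the equilibrium constant (k = 7.79 M⁻¹ h⁻¹)
    D + G + L → G + Q (k = 378 M⁻² h⁻¹)
    2 X → E (k = 19.0 M⁻¹ h⁻¹)

At 10.0 d the slowest mode of the flask had a half-life of 3.90 d, a rate of 0.178 d⁻¹, and b times the c_D then standing, 69.9 mM, gives 0.178 d⁻¹. In the neighbour flask with 1.00 equiv of D, D stood at 5.43% of its charge at 10.0 d and c reached 47.3%.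

The runs were computed with constants of no real substance, noise included.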